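A minute is the unit I count in here, and a minute at 30 °C is not worth a minute at 60 °C.

all flasks: protic impurity 0.440 mM; time 25 min

|  | substrate | partner | remark | temperature |
|---|---|---|---|---|
| birch | 0.022 M | 0.0550 M (fed, over 15 min) | the addition at 30 °C, then warmed to 60 °C; the feed brings no volume worth counting |  |
| larch | 0.022 M (fed, over 15 min) | 0.0550 M | all else is in the flask from the start; the feed brings no volume worth counting | 60 °C |
| cedar | 0.022 M | 0.0550 M | everything together at the start | 60 °C |
| oak | 0.022 M | 0.0550 M | everything together at the start at 30 °C, warmed to 60 °C at 15 min |  |
| alder | 0.022 M (in portions, 5, over 15 min) | 0.0550 M | first portion at the start, last at 15 min | 60 °C |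

    partner → second intermediate (k1 = 0.011 s⁻¹, Ea1 = 101 kJ mol⁻¹)
    substrate → open intermediate (k2 = 0.0032 s⁻¹, Ea2 = 97.0 kJ mol⁻¹)
    partner + protic impurity → quenched reagent (k3 = 9.5 M⁻¹ s⁻¹, Ea3 = 55.0 kJ mol⁻¹)
    open intermediate + second intermediate → target (k4 = 0.21 M⁻¹ s⁻¹, Ea4 = 41.0 kJ mol⁻¹)
    substrate ⇌ dormant form (K5 = 0.39, k5 = 0.0036 s⁻¹, Ea5 = 90.0 kJ mol⁻¹, ΔH5 = 23.0 kJ mol⁻¹)
    substrate + open intermediate → side product (k6 = 0.022 M⁻¹ s⁻¹, Ea6 = 53.0 kJ mol⁻¹)
    (constants at 60 °C)

- a species is counted by the substrate in it: one side product counts as two
- the constants hold at 60 °C; other temperatures follow from the activation energies and enthalpies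

- the flask with the highest amount of target, in percent of the substrate charged ("all alike" if they lie within 1.5 percentage points) (birch / larch / cedar / oak / alder / all alike)
- final target, as a percentage of the substrate charged, in birch
- final target, as a percentage of the substrate charged, in larch
- final target, as a percentage of the substrate charged, in cedar
- final target, as a percentage of the substrate charged, in oak
- final target, as a percentage of the substrate charged, in alder

Substrate is the limiting reagent, since I charge 0.022 M of it against 0.0550 M of partner, even after the protic impurity has taken its 0.440 mM. So I write the balance of substrate. At 60 °C, substrate and dormant form exchange in about 1.30 min, which is shorter than the time the opening step needs, so I treat the two as one pool that drains through its substrate part: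

pool lifetime = (1 + 0.39) / 0.0032 s⁻¹ = 7.24 min

I call this the pool lifetime, the time in which substrate and dormant form together fall by a factor e. With the constants carried down to 30 °C, the same formula gives 195 min, so a hot minute does 26.9 times the work of a cold one.

Cedar and oak hold the same charge and differ in their first 15 min, which oak spends cold:

pool left in cedar = 3.16%

pool left in oak = 23.3%

Open intermediate then meets second intermediate, for which I take 0.0326 M, what the partner charge gives once it has turned over and the protic impurity and the whole substrate charge have taken their share. That makes its loss at 60 °C pseudo-first-order, with a lifetime of about 2.44 min. This is shorter than the pool lifetime, so I let open intermediate trail the pool, and I reckon pool and open intermediate together at 1.51 times the pool. Before any side product, I reckon target at 95.2% in cedar and 64.8% in oak, and I stop there.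

The forecast names cedar as the best flask, with 65% in birch, 82% in larch, 90% in cedar, 66% in oak and 81.5% in alder. Its ground is that “what counts is how long the substrate spends hot”. Its cedar figure lies below mine, and its oak figure lies beside mine.

The simulation gives cedar as the best flask, with 65.9% in birch, 83.1% in larch, 91.7% in cedar, 66.1% in oak and 82.1% in alder. In cedar, half of the partner's turnover is done by 1.05 min and half of the opening by 4.37 min, so the opening runs later. At the stop, cedar's pool stands at 3.63% against my 3.16%. Cedar left until 40 min is the further case, where the pool lifetime and the trailing factor give an unfinished share of 0.602%. That flask holds 0.766% as substrate, dormant form and open intermediate, with target at 96.0%.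

The numbers are invented; the run is a simulation.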